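The constants are made up; the run is a simulation.

If two mirror-image substrates meet one single-handed partner at one temperature, the excess in the products can be read from the two rate constants at that temperature for as long as the two substrates stand equal, so I started my reckoning of these flasks from that comparison.

| flask | left-handed substrate | gas | right-handed substrate | time | remark | temperature |
|---|---|---|---|---|---|---|
| dawn | 1.1 M | 150 mM (held) | 1.1 M | 5.0 s | at 70 °C until 4.0 s, from then on at 130 °C |  |
| dusk | 1.1 M | 150 mM (held) | 1.1 M | 5.0 s |  | 70 °C |
| summer | 1.1 M | 150 mM (held) | 1.1 M | 5.0 s |  | 130 °C |
| autumn | 1.1 M | 150 mM (held) | 1.1 M | 5.0 s |  | 100 °C |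

    2 partner → self-condensation product (k1 = 8.61 M⁻¹ s⁻¹, Ea1 = 55.0 kJ mol⁻¹)
    partner ⇌ dormant form (K2 = 8.1, k2 = 0.0139 s⁻¹, Ea2 = 99.0 kJ mol⁻¹, ΔH2 = −47.0 kJ mol⁻¹)
    partner + left-handed substrate → left-handed product (k3 = 1.85 M⁻¹ s⁻¹, Ea3 = 70.0 kJ mol⁻¹)
    left-handed substrate ⇌ right-handed substrate (k4 = 0.181 s⁻¹, Ea4 = 84.0 kJ mol⁻¹)
    partner + right-handed substrate → right-handed product (k5 = 1.14 M⁻¹ s⁻¹, Ea5 = 41.0 kJ mol⁻¹)
    gas ⇌ partner, rate k6*(csat - [partner]) (k6 = 1.29 s⁻¹, csat = 150 mM)
    (constants at 100 °C)

- partner is single-handed; left-handed substrate and right-handed substrate are mirror images of each other, charged as a racemate, each of them at the stated concentration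
- where a step has two of a species, its rate is k times that concentration squared, and two are used at each turn
- at the start none of partner is dissolved
- all constants are for 100 °C and move with temperature by the activation energies and enthalpies
- an excess is the difference of the two amounts in percent of their sum
- an excess is below zero if the other one leads
- the handed part of partner does not stay in what it makes, so the products of the two hands are mirror images too

- which flask leads in excess of left-handed product over right-handed product ("all alike" within 1.5 percentage points) (dawn / dusk / summer / autumn / all alike)
- excess of left-handed product over right-handed product at the end, dawn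
- excess of left-handed product over right-handed product at the end, dusk
- excess of left-handed product over right-handed product at the end, summer
- excess of left-handed product over right-handed product at the end, autumn

At 70 °C I reckoned 0.717 for the selectivity factor, the constant of the step to left-handed product over that of the step to right-handed product at one temperature; it came to 3.25 at 130 °C and 1.62 at 100 °C. In my first extreme the substrate hands turned into each other at once, so they stood equal, each product grew in proportion to its constant, and the excess was the factor minus one over the factor plus one: −16.5% for dusk, 53.0% for summer and 23.7% for autumn. In my other extreme the hands never turned, so the favoured hand fell behind and the excess shrank in size as conversion grew.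

To place the real flasks between these, I needed the level of partner, which I set where the gas supplied it as fast as the substrate took it, leaving self-condensation out. Substrate took partner at 0.678 s⁻¹ when cold and 14.3 s⁻¹ when hot, which gave partner levels of 0.0983 M and 0.0124 M. In summer the hands drew apart at 0.0855 s⁻¹ while turning closed them at 2.71 s⁻¹, so summer lay near my first extreme. In dusk the hands could part by about 5.00% in the whole run, so dusk lay near it too.

For dawn I mixed two batches. I estimated that the cold stretch made 0.267 M of product at the dusk excess and that the hot second made 0.276 M at the summer excess, counting the partner stock and the gas taken up in that second. That gave 18.8% for dawn, and my ranking put summer ahead.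

The forecast also chose summer, with 19% for dawn (15% to 23%), −15.3% for dusk (−16.5% to −14%), 52% for summer (49% to 54%) and 22% for autumn (20% to 24%). Its summer and autumn figures were smaller than mine, and its grounds included “fast racemisation when hot keeping the substrate near racemic so that summer stays close to its kinetic limit”.

The simulation put summer ahead, with 19.5% for dawn, −15.6% for dusk, 51.8% for summer and 21.9% for autumn. In dusk at 5.00 s, the half-life of partner was 2.7 s by the step to left-handed product and 2.0 s by the step to right-handed product, a read ratio of 0.741 beside the selectivity factor of 0.717. For a flask like dusk kept at 95 °C, the factor came to 1.43, which gave 17.7%, and that flask stood at 16.2%.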